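Feature (labdane numbering): ring A (C1–C5, C10) carries its only oxygen on C2 and ring B (C5–C10) its only unsaturation as the C8=C17 methylene, so C2 can be an acyl radical that closes ring A onto an isopropenyl group (C10, C1, C20), and C17 can carry the tin that leaves once ring B has closed.  
Cuts: C1–C2 and C9–C10 in one operation (back to an open-chain phenylselenoester with a Z-allylstannane), then C8=C9 (Wittig), C2–C3 (one-carbon Wittig homologation), the two C4–CH3 bonds (enolate methylation) and the ring alkene of limonene (ozonolysis).  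
Forward: ring-opened (S)-limonene is oxygenated at C17 and joined at C8=C9 to the C9–C15 chain from (R)-citronellol; the C4 methyls, C2, tin and selenium are then added; ring A and then ring B close in the radical step; C2 and C15 are adjusted last.  
Stereochemistry: C5 from limonene, C13 from citronellol, the Z-alkene from the α-silyloxy ketone Wittig reaction, C10 and C9 from the chair–chair cascade (ruled by C5 and the alkene geometry), C2 from hydride attack on the α face.

Key step: step 17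

Remark: TBS = tert-butyldimethylsilyl, TBDPS = tert-butyldiphenylsilyl; comments use labdane atom numbers, names use systematic chain numbers; C15 is carried as a TBDPS ether (not an ester) so that no second carboxyl derivative competes in the enolate methylation, the stannylation and the selenoester formation.

Step 1  
Reactants: 1 (S)-(−)-limonene  
Product: 4 (5S)-7,7-dimethoxy-5-(prop-1-en-2-yl)heptan-2-one, via methoxy hydroperoxide aldehyde 2 (not isolated), via acetal hydroperoxide 3 (not isolated)  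
Conditions: O3 (1 equiv, Sudan red 7B end point), CH2Cl2/MeOH, −78 °C; TsOH·H2O (cat.), rt; NaHCO3, Me2S, rt  
Reagents that add atoms: ozone, O=[O+][O-]; methanol, CO  
Why: Unsymmetrical ozonolysis: ozone prefers the trisubstituted ring alkene over the isopropenyl group, methanol traps the ketone-side carbonyl oxide as a methoxy hydroperoxide so that only the free aldehyde is acetalised before Me2S reduction releases the ketone, and the stereocentre (later C5) is not touched.

Step 2  
Reactants: 4 (5S)-7,7-dimethoxy-5-(prop-1-en-2-yl)heptan-2-one  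
Product: 6 tert-butyl{[(5S)-7,7-dimethoxy-5-(prop-1-en-2-yl)hept-1-en-2-yl]oxy}dimethylsilane, via lithium enolate 5 (not isolated)  
Conditions: LiN(i-Pr)2, THF, −78 °C; TBSCl, DMPU, −78 → 0 °C  
Reagents that add atoms: tert-butyldimethylsilyl chloride, CC(C)(C)[Si](C)(C)Cl  
Why: Kinetic deprotonation of the methyl ketone at −78 °C takes place at the methyl group and O-silylation fixes this enolate as the terminal silyl enol ether (kinetic enol silane formation), the acetal being inert to base.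

Step 3  
Reactants: 6 tert-butyl{[(5S)-7,7-dimethoxy-5-(prop-1-en-2-yl)hept-1-en-2-yl]oxy}dimethylsilane  
Product: 8 (5S)-1-(TBS-oxy)-7,7-dimethoxy-5-(prop-1-en-2-yl)heptan-2-one, via silyloxy epoxide 7 (not isolated)  
Conditions: mCPBA (1 equiv), NaHCO3, CH2Cl2, −20 → 0 °C  
Reagents that add atoms: 3-chloroperoxybenzoic acid, OOC(=O)c1cccc(Cl)c1  
Why: Rubottom oxidation: the peracid epoxidises the electron-rich enol ether much faster than the isopropenyl group and the silyloxy epoxide opens with 1,4-silyl shift to the α-silyloxy ketone, which puts the oxygen on the future C17.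

Step 4  
Reactants: 9 (R)-(+)-β-citronellol  
Product: 10 tert-butyl{[(3R)-3,7-dimethyloct-6-en-1-yl]oxy}diphenylsilane  
Conditions: TBDPSCl, imidazole, DMF, rt  
Reagents that add atoms: tert-butyldiphenylsilyl chloride, CC(C)(C)[Si](Cl)(c1ccccc1)c1ccccc1  
Why: Silylation of a primary alcohol with a silyl chloride and imidazole is routine and gives an ether that withstands every later step up to the fluoride deprotection.

Step 5  
Reactants: 10 tert-butyl{[(3R)-3,7-dimethyloct-6-en-1-yl]oxy}diphenylsilane  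
Product: 12 (4R)-6-(TBDPS-oxy)-4-methylhexan-1-ol, via aldehyde 11 (not isolated)  
Conditions: O3, CH2Cl2/MeOH, −78 °C; NaBH4, −78 °C → rt  
Reagents that add atoms: ozone, O=[O+][O-]  
Why: Ozonolysis of the trisubstituted alkene with reductive work-up by NaBH4 delivers the primary alcohol at the former alkene carbon, and neither reagent affects the silyl ether or the stereocentre.

Step 6  
Reactants: 12 (4R)-6-(TBDPS-oxy)-4-methylhexan-1-ol  
Product: 13 tert-butyl{[(3R)-6-iodo-3-methylhexyl]oxy}diphenylsilane  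
Conditions: I2, PPh3, imidazole, CH2Cl2, 0 °C → rt  
Reagents that add atoms: iodine, [I][I]  
Why: Appel-type iodination: the alcohol is activated as an oxyphosphonium ion and displaced by iodide in an SN2 reaction at a primary carbon.

Step 7  
Reactants: 13 tert-butyl{[(3R)-6-iodo-3-methylhexyl]oxy}diphenylsilane  
Product: 14 [(4R)-6-(TBDPS-oxy)-4-methylhexyl]triphenylphosphonium iodide  
Conditions: PPh3, MeCN, reflux  
Reagents that add atoms: triphenylphosphine, c1ccccc1P(c1ccccc1)c1ccccc1  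
Why: SN2 quaternisation of triphenylphosphine by the primary iodide gives the salt for the Wittig reaction.

Step 8  
Reactants: 14 [(4R)-6-(TBDPS-oxy)-4-methylhexyl]triphenylphosphonium iodide; 8 (5S)-1-(TBS-oxy)-7,7-dimethoxy-5-(prop-1-en-2-yl)heptan-2-one  
Product: 16 (3S,6Z,10R)-12-(TBDPS-oxy)-6-(TBS-oxymethyl)-1,1-dimethoxy-10-methyl-3-(prop-1-en-2-yl)dodec-6-ene, via phosphorus ylide 15 (not isolated)  
Conditions: KN(SiMe3)2, THF, −78 → 0 °C; then 8, THF, −78 °C → rt  
Reagents that add atoms: none  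
Why: Wittig olefination of an α-silyloxy ketone with a non-stabilised ylide under lithium-free conditions is known to place the ylide alkyl group cis to the CH2O substituent, so C11 ends up cis to C17 and trans to C7 (Z), while C5 and C13 are remote and unchanged.

Step 9  
Reactants: 16 (3S,6Z,10R)-12-(TBDPS-oxy)-6-(TBS-oxymethyl)-1,1-dimethoxy-10-methyl-3-(prop-1-en-2-yl)dodec-6-ene  
Product: 17 (3S,6Z,10R)-12-(TBDPS-oxy)-6-(TBS-oxymethyl)-10-methyl-3-(prop-1-en-2-yl)dodec-6-enal  
Conditions: pyridinium p-toluenesulfonate (cat.), acetone/H2O, rt → 40 °C  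
Reagents that add atoms: water, O  
Why: Acid-catalysed acetal hydrolysis: a dimethyl acetal of an aliphatic aldehyde is cleaved by pyridinium tosylate in wet acetone much faster than a primary TBS ether, and the TBDPS ether is inert.

Step 10  
Reactants: 17 (3S,6Z,10R)-12-(TBDPS-oxy)-6-(TBS-oxymethyl)-10-methyl-3-(prop-1-en-2-yl)dodec-6-enal  
Product: 19 (3R,6Z,10R)-12-(TBDPS-oxy)-6-(TBS-oxymethyl)-2,2,10-trimethyl-3-(prop-1-en-2-yl)dodec-6-enal, via monomethyl aldehyde 18 (not isolated)  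
Conditions: KOtBu (3 equiv), MeI (excess), THF, 0 °C → rt  
Reagents that add atoms: iodomethane, CI  
Why: Exhaustive α-methylation of the aldehyde through its potassium enolate (enolate C-alkylation) ends at the quaternary C4 because no α-hydrogen is left, and the molecule holds no other enolisable carbonyl group.

Step 11  
Reactants: 19 (3R,6Z,10R)-12-(TBDPS-oxy)-6-(TBS-oxymethyl)-2,2,10-trimethyl-3-(prop-1-en-2-yl)dodec-6-enal  
Product: 20 (4R,7Z,11R)-13-(TBDPS-oxy)-7-(TBS-oxymethyl)-1-methoxy-3,3,11-trimethyl-4-(prop-1-en-2-yl)trideca-1,7-diene (E/Z mixture at C1=C2)  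
Conditions: Ph3P(CH2OMe)Cl, KOtBu, THF, 0 °C → rt  
Reagents that add atoms: (methoxymethyl)triphenylphosphonium chloride, [Cl-].COC[P+](c1ccccc1)(c1ccccc1)c1ccccc1  
Why: Wittig olefination with methoxymethylidenetriphenylphosphorane works on α-quaternary aldehydes and adds C2 as an enol ether, whose geometry is of no consequence.

Step 12  
Reactants: 20 (4R,7Z,11R)-13-(TBDPS-oxy)-7-(TBS-oxymethyl)-1-methoxy-3,3,11-trimethyl-4-(prop-1-en-2-yl)trideca-1,7-diene  
Product: 22 (4R,7Z,11R)-13-(TBDPS-oxy)-7-(hydroxymethyl)-3,3,11-trimethyl-4-(prop-1-en-2-yl)tridec-7-enal, via silyloxy aldehyde 21 (not isolated)  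
Conditions: 1 M aq HCl/THF (1:4), 0 °C → rt  
Reagents that add atoms: water, O  
Why: Dilute aqueous acid hydrolyses the enol ether to the homologous aldehyde and then removes the primary allylic TBS group (acid hydrolysis), while the TBDPS ether and the three alkenes are stable at this acidity.

Step 13  
Reactants: 22 (4R,7Z,11R)-13-(TBDPS-oxy)-7-(hydroxymethyl)-3,3,11-trimethyl-4-(prop-1-en-2-yl)tridec-7-enal  
Product: 24 (4R,7Z,11R)-13-(TBDPS-oxy)-7-(chloromethyl)-3,3,11-trimethyl-4-(prop-1-en-2-yl)tridec-7-enal, via allylic mesylate 23 (not isolated)  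
Conditions: MsCl, 2,4,6-collidine, LiCl, DMF, 0 °C  
Reagents that add atoms: lithium chloride, [Li+].[Cl-]  
Why: Chlorination through the mesylate with LiCl and collidine converts a primary allylic alcohol into the chloride by direct SN2 displacement without allylic shift or loss of alkene geometry, and the weak base does not enolise the aldehyde.

Step 14  
Reactants: 24 (4R,7Z,11R)-13-(TBDPS-oxy)-7-(chloromethyl)-3,3,11-trimethyl-4-(prop-1-en-2-yl)tridec-7-enal  
Product: 25 (4R,7Z,11R)-13-(TBDPS-oxy)-7-(chloromethyl)-3,3,11-trimethyl-4-(prop-1-en-2-yl)tridec-7-enoic acid  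
Conditions: NaClO2, NaH2PO4, 2-methyl-2-butene (large excess), t-BuOH/H2O, 0 °C → rt  
Reagents that add atoms: sodium chlorite, [Na+].[O-]Cl=O  
Why: Pinnick oxidation turns the aldehyde into the acid under buffered conditions, and excess 2-methyl-2-butene removes hypochlorite before it can attack the alkenes.

Step 15  
Reactants: 25 (4R,7Z,11R)-13-(TBDPS-oxy)-7-(chloromethyl)-3,3,11-trimethyl-4-(prop-1-en-2-yl)tridec-7-enoic acid  
Product: 27 (4R,7Z,11R)-13-(TBDPS-oxy)-3,3,11-trimethyl-4-(prop-1-en-2-yl)-7-[(tributylstannyl)methyl]tridec-7-enoic acid, via lithium carboxylate 26 (not isolated)  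
Conditions: LiN(SiMe3)2 (1 equiv), THF, −78 °C; Bu3SnLi (from Bu3SnH and LiN(i-Pr)2, THF, 0 °C), −78 °C; pH 6 phosphate buffer  
Reagents that add atoms: tributylstannyllithium, [Li][Sn](CCCC)(CCCC)CCCC  
Why: Once the acid is held as its inert lithium carboxylate, the soft stannyl anion displaces the primary allylic chloride by SN2 at −78 °C, which keeps the alkene geometry (stannyl anion alkylation).

Step 16  
Reactants: 27 (4R,7Z,11R)-13-(TBDPS-oxy)-3,3,11-trimethyl-4-(prop-1-en-2-yl)-7-[(tributylstannyl)methyl]tridec-7-enoic acid  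
Product: 28 Se-phenyl (4R,7Z,11R)-13-(TBDPS-oxy)-3,3,11-trimethyl-4-(prop-1-en-2-yl)-7-[(tributylstannyl)methyl]tridec-7-eneselenoate  
Conditions: PhSeSePh, PBu3, Et3N, CH2Cl2, 0 °C → rt  
Reagents that add atoms: diphenyl diselenide, c1ccccc1[Se][Se]c1ccccc1  
Why: Selenoester formation by phosphine–diselenide activation runs through an acyloxyphosphonium ion under non-acidic conditions (Et3N present) that should leave the allylstannane intact.

Step 17  
Reactants: 28 Se-phenyl (4R,7Z,11R)-13-(TBDPS-oxy)-3,3,11-trimethyl-4-(prop-1-en-2-yl)-7-[(tributylstannyl)methyl]tridec-7-eneselenoate  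
Product: 29 (5S,9S,10S,13R)-15-(TBDPS-oxy)labd-8(17)-en-2-one  
Conditions: Bu3SnSnBu3 (0.1 equiv), benzene (5 mM), sunlamp, 80 °C  
Reagents that add atoms: none  
Why: A tributylstannyl radical abstracts the phenylselanyl group from C2, and the acyl radical adds to the unsubstituted terminus C1 of the isopropenyl group (6-endo-trig closure of ring A, favoured over 5-exo by the methyl group on C10 and helped by the C4 gem-dimethyl group) to give the tertiary C10 radical. This radical adds to C9 of the allylstannane (6-endo-trig closure of ring B), and the C8 radical so formed expels the stannyl radical from C17 by β-scission, which fixes the exocyclic C8=C17 alkene and carries the chain. The closest known reaction types are 6-endo acyl radical polyene cyclisations of selenoesters and intramolecular SH2' reactions of allylstannanes. C10 is set by a chair–chair transition state with the C6 chain equatorial on C5, so that C9 bonds to C10 on the face that leaves C20 axial and anti to H5 (trans ring fusion), and C9 is set by the alkene geometry, because C11, being trans to C7, takes the equatorial position and H9 the axial α position. The step needs 6-endo regioselectivity twice and no early quench of the C10 radical: the first is secured by attack at the CH2 terminus C1 and at the less substituted alkene carbon C9, the second by the absence of a stoichiometric hydrogen donor and by high dilution.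

Step 18  
Reactants: 29 (5S,9S,10S,13R)-15-(TBDPS-oxy)labd-8(17)-en-2-one  
Product: 30 (2R,5S,9S,10S,13R)-15-(TBDPS-oxy)labd-8(17)-en-2-ol (2β-alcohol)  
Conditions: Li[HB(s-Bu)3], THF, −78 °C; H2O  
Reagents that add atoms: none  
Why: Substrate-controlled hydride reduction: the β face of C2 is screened by the axial methyl groups C19 and C20, so the bulky borohydride adds from the α face and gives the axial 2β-alcohol.

Step 19  
Reactants: 30 (2R,5S,9S,10S,13R)-15-(TBDPS-oxy)labd-8(17)-en-2-ol  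
Product: 31 (2R,5S,9S,10S,13R)-15-(TBDPS-oxy)labd-8(17)-en-2-yl acetate  
Conditions: Ac2O, DMAP, pyridine, rt → 40 °C  
Reagents that add atoms: acetic anhydride, CC(=O)OC(C)=O  
Why: DMAP-catalysed acylation with acetic anhydride esterifies even a hindered axial secondary alcohol, and the silyl ether and alkene are unaffected.

Step 20  
Reactants: 31 (2R,5S,9S,10S,13R)-15-(TBDPS-oxy)labd-8(17)-en-2-yl acetate  
Product: 32 (2R,5S,9S,10S,13R)-15-hydroxylabd-8(17)-en-2-yl acetate  
Conditions: Bu4NF, AcOH, THF, rt  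
Reagents that add atoms: none  
Why: Fluoride-induced desilylation frees the C15 alcohol, and buffering with acetic acid keeps the medium from hydrolysing the acetate.

Step 21  
Reactants: 32 (2R,5S,9S,10S,13R)-15-hydroxylabd-8(17)-en-2-yl acetate  
Product: 34 (2R,5S,9S,10S,13R)-2-acetoxylabd-8(17)-en-15-oic acid (CNP0205865.1), via aldehyde 33 (not isolated)  
Conditions: TEMPO (cat.), PhI(OAc)2, MeCN/H2O, rt  
Reagents that add atoms: water, O  
Why: Oxoammonium-mediated oxidation (TEMPO with PhI(OAc)2 in aqueous acetonitrile) takes the primary alcohol through the aldehyde and its hydrate to the acid without affecting the acetate or the exocyclic alkene.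

Compound list  
1 | (S)-(−)-limonene | CC1=CC[C@H](CC1)C(C)=C | starting material  
2 | (3S)-6-hydroperoxy-6-methoxy-3-(prop-1-en-2-yl)heptanal (C6 epimers) | O=CC[C@H](CCC(C)(OC)OO)C(C)=C | intermediate  
3 | (5S)-2-hydroperoxy-2,7,7-trimethoxy-5-(prop-1-en-2-yl)heptane (C2 epimers) | COC(OC)C[C@H](CCC(C)(OC)OO)C(C)=C | intermediate  
4 | (5S)-7,7-dimethoxy-5-(prop-1-en-2-yl)heptan-2-one | COC(OC)C[C@H](CCC(C)=O)C(C)=C | intermediate  
5 | lithium (5S)-7,7-dimethoxy-5-(prop-1-en-2-yl)hept-1-en-2-olate | COC(OC)C[C@H](CCC(=C)O[Li])C(C)=C | intermediate  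
6 | tert-butyl{[(5S)-7,7-dimethoxy-5-(prop-1-en-2-yl)hept-1-en-2-yl]oxy}dimethylsilane | COC(OC)C[C@H](CCC(=C)O[Si](C)(C)C(C)(C)C)C(C)=C | intermediate  
7 | tert-butyl({2-[(3S)-5,5-dimethoxy-3-(prop-1-en-2-yl)pentyl]oxiran-2-yl}oxy)dimethylsilane (epoxide epimers) | COC(OC)C[C@H](CCC1(CO1)O[Si](C)(C)C(C)(C)C)C(C)=C | intermediate  
8 | (5S)-1-(TBS-oxy)-7,7-dimethoxy-5-(prop-1-en-2-yl)heptan-2-one | COC(OC)C[C@H](CCC(=O)CO[Si](C)(C)C(C)(C)C)C(C)=C | intermediate  
9 | (R)-(+)-β-citronellol, (3R)-3,7-dimethyloct-6-en-1-ol | CC(C)=CCC[C@@H](C)CCO | starting material  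
10 | tert-butyl{[(3R)-3,7-dimethyloct-6-en-1-yl]oxy}diphenylsilane | CC(C)=CCC[C@@H](C)CCO[Si](c1ccccc1)(c1ccccc1)C(C)(C)C | intermediate  
11 | (4R)-6-(TBDPS-oxy)-4-methylhexanal | O=CCC[C@@H](C)CCO[Si](c1ccccc1)(c1ccccc1)C(C)(C)C | intermediate  
12 | (4R)-6-(TBDPS-oxy)-4-methylhexan-1-ol | OCCC[C@@H](C)CCO[Si](c1ccccc1)(c1ccccc1)C(C)(C)C | intermediate  
13 | tert-butyl{[(3R)-6-iodo-3-methylhexyl]oxy}diphenylsilane | ICCC[C@@H](C)CCO[Si](c1ccccc1)(c1ccccc1)C(C)(C)C | intermediate  
14 | [(4R)-6-(TBDPS-oxy)-4-methylhexyl]triphenylphosphonium iodide | [I-].c1ccccc1[P+](c1ccccc1)(c1ccccc1)CCC[C@@H](C)CCO[Si](c1ccccc1)(c1ccccc1)C(C)(C)C | intermediate  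
15 | [(4R)-6-(TBDPS-oxy)-4-methylhexylidene]triphenylphosphorane | c1ccccc1P(c1ccccc1)(c1ccccc1)=CCC[C@@H](C)CCO[Si](c1ccccc1)(c1ccccc1)C(C)(C)C | intermediate  
16 | (3S,6Z,10R)-12-(TBDPS-oxy)-6-(TBS-oxymethyl)-1,1-dimethoxy-10-methyl-3-(prop-1-en-2-yl)dodec-6-ene | COC(OC)C[C@H](CC/C(CO[Si](C)(C)C(C)(C)C)=C/CC[C@@H](C)CCO[Si](c1ccccc1)(c1ccccc1)C(C)(C)C)C(C)=C | intermediate  
17 | (3S,6Z,10R)-12-(TBDPS-oxy)-6-(TBS-oxymethyl)-10-methyl-3-(prop-1-en-2-yl)dodec-6-enal | O=CC[C@H](CC/C(CO[Si](C)(C)C(C)(C)C)=C/CC[C@@H](C)CCO[Si](c1ccccc1)(c1ccccc1)C(C)(C)C)C(C)=C | intermediate  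
18 | (3S,6Z,10R)-12-(TBDPS-oxy)-6-(TBS-oxymethyl)-2,10-dimethyl-3-(prop-1-en-2-yl)dodec-6-enal (C2 epimers) | O=CC(C)[C@H](CC/C(CO[Si](C)(C)C(C)(C)C)=C/CC[C@@H](C)CCO[Si](c1ccccc1)(c1ccccc1)C(C)(C)C)C(C)=C | intermediate  
19 | (3R,6Z,10R)-12-(TBDPS-oxy)-6-(TBS-oxymethyl)-2,2,10-trimethyl-3-(prop-1-en-2-yl)dodec-6-enal | O=CC(C)(C)[C@H](CC/C(CO[Si](C)(C)C(C)(C)C)=C/CC[C@@H](C)CCO[Si](c1ccccc1)(c1ccccc1)C(C)(C)C)C(C)=C | intermediate  
20 | (4R,7Z,11R)-13-(TBDPS-oxy)-7-(TBS-oxymethyl)-1-methoxy-3,3,11-trimethyl-4-(prop-1-en-2-yl)trideca-1,7-diene (E/Z at C1=C2) | COC=CC(C)(C)[C@H](CC/C(CO[Si](C)(C)C(C)(C)C)=C/CC[C@@H](C)CCO[Si](c1ccccc1)(c1ccccc1)C(C)(C)C)C(C)=C | intermediate  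
21 | (4R,7Z,11R)-13-(TBDPS-oxy)-7-(TBS-oxymethyl)-3,3,11-trimethyl-4-(prop-1-en-2-yl)tridec-7-enal | O=CCC(C)(C)[C@H](CC/C(CO[Si](C)(C)C(C)(C)C)=C/CC[C@@H](C)CCO[Si](c1ccccc1)(c1ccccc1)C(C)(C)C)C(C)=C | intermediate  
22 | (4R,7Z,11R)-13-(TBDPS-oxy)-7-(hydroxymethyl)-3,3,11-trimethyl-4-(prop-1-en-2-yl)tridec-7-enal | O=CCC(C)(C)[C@H](CC/C(CO)=C/CC[C@@H](C)CCO[Si](c1ccccc1)(c1ccccc1)C(C)(C)C)C(C)=C | intermediate  
23 | (4R,7Z,11R)-13-(TBDPS-oxy)-7-[(methanesulfonyloxy)methyl]-3,3,11-trimethyl-4-(prop-1-en-2-yl)tridec-7-enal | O=CCC(C)(C)[C@H](CC/C(COS(C)(=O)=O)=C/CC[C@@H](C)CCO[Si](c1ccccc1)(c1ccccc1)C(C)(C)C)C(C)=C | intermediate  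
24 | (4R,7Z,11R)-13-(TBDPS-oxy)-7-(chloromethyl)-3,3,11-trimethyl-4-(prop-1-en-2-yl)tridec-7-enal | O=CCC(C)(C)[C@H](CC/C(CCl)=C/CC[C@@H](C)CCO[Si](c1ccccc1)(c1ccccc1)C(C)(C)C)C(C)=C | intermediate  
25 | (4R,7Z,11R)-13-(TBDPS-oxy)-7-(chloromethyl)-3,3,11-trimethyl-4-(prop-1-en-2-yl)tridec-7-enoic acid | OC(=O)CC(C)(C)[C@H](CC/C(CCl)=C/CC[C@@H](C)CCO[Si](c1ccccc1)(c1ccccc1)C(C)(C)C)C(C)=C | intermediate  
26 | lithium (4R,7Z,11R)-13-(TBDPS-oxy)-7-(chloromethyl)-3,3,11-trimethyl-4-(prop-1-en-2-yl)tridec-7-enoate | [Li+].[O-]C(=O)CC(C)(C)[C@H](CC/C(CCl)=C/CC[C@@H](C)CCO[Si](c1ccccc1)(c1ccccc1)C(C)(C)C)C(C)=C | intermediate  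
27 | (4R,7Z,11R)-13-(TBDPS-oxy)-3,3,11-trimethyl-4-(prop-1-en-2-yl)-7-[(tributylstannyl)methyl]tridec-7-enoic acid | OC(=O)CC(C)(C)[C@H](CC/C(C[Sn](CCCC)(CCCC)CCCC)=C/CC[C@@H](C)CCO[Si](c1ccccc1)(c1ccccc1)C(C)(C)C)C(C)=C | intermediate  
28 | Se-phenyl (4R,7Z,11R)-13-(TBDPS-oxy)-3,3,11-trimethyl-4-(prop-1-en-2-yl)-7-[(tributylstannyl)methyl]tridec-7-eneselenoate | O=C([Se]c1ccccc1)CC(C)(C)[C@H](CC/C(C[Sn](CCCC)(CCCC)CCCC)=C/CC[C@@H](C)CCO[Si](c1ccccc1)(c1ccccc1)C(C)(C)C)C(C)=C | intermediate  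
29 | (5S,9S,10S,13R)-15-(TBDPS-oxy)labd-8(17)-en-2-one | C=C1CC[C@H]2C(C)(C)CC(=O)C[C@]2(C)[C@H]1CC[C@@H](C)CCO[Si](c1ccccc1)(c1ccccc1)C(C)(C)C | intermediate  
30 | (2R,5S,9S,10S,13R)-15-(TBDPS-oxy)labd-8(17)-en-2-ol (2β-OH) | C=C1CC[C@H]2C(C)(C)C[C@@H](O)C[C@]2(C)[C@H]1CC[C@@H](C)CCO[Si](c1ccccc1)(c1ccccc1)C(C)(C)C | intermediate  
31 | (2R,5S,9S,10S,13R)-15-(TBDPS-oxy)labd-8(17)-en-2-yl acetate | C=C1CC[C@H]2C(C)(C)C[C@@H](OC(C)=O)C[C@]2(C)[C@H]1CC[C@@H](C)CCO[Si](c1ccccc1)(c1ccccc1)C(C)(C)C | intermediate  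
32 | (2R,5S,9S,10S,13R)-15-hydroxylabd-8(17)-en-2-yl acetate | C=C1CC[C@H]2C(C)(C)C[C@@H](OC(C)=O)C[C@]2(C)[C@H]1CC[C@@H](C)CCO | intermediate  
33 | (2R,5S,9S,10S,13R)-15-oxolabd-8(17)-en-2-yl acetate | C=C1CC[C@H]2C(C)(C)C[C@@H](OC(C)=O)C[C@]2(C)[C@H]1CC[C@@H](C)CC=O | intermediate  
34 | (2R,5S,9S,10S,13R)-2-acetoxylabd-8(17)-en-15-oic acid (2β-acetate, CNP0205865.1) | C=C1CC[C@H]2C(C)(C)C[C@@H](OC(C)=O)C[C@]2(C)[C@H]1CC[C@@H](C)CC(=O)O | target

Total step count: 21.  
Longest linear sequence: 18 steps (from 9: steps 4–7, then 8–21); the limonene branch is 17 steps (1–3, then 8–21).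

Steps most likely to fail

Step 17. Reversible addition of stannyl radicals to the allylstannane may scramble the C8=C9 geometry before cyclisation and so erode the configuration at C9. The slow second ring closure may also lose out to hydrogen transfer to the C10 radical, and the chain may break down at high dilution. The fallback separates the leaving group on C17 from the chain carrier. It sets out from chloro acid 25: displacement with PhSO2Na in DMF should give the allyl sulfone acid F1, and PhSeSePh/PBu3 then gives the sulfonyl selenoester F2. Irradiation of F2 with one equivalent of Bu3SnSnBu3 in benzene should run the same two ring closures, now ended by β-loss of a phenylsulfonyl radical from C17, with tin supplied stoichiometrically instead of by chain transfer. It comes back to the route at ketone 29.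

Step 15. The stannyl anion may be quenched by residual acidic protons, substitution on the aggregated carboxylate may be slow, and the allylstannane may be lost by protodestannylation when the acid is set free. The fallback masks the acid and sets out from chloro acid 25. Me3SiCHN2 in MeOH/toluene gives the methyl ester F3, Bu3SnLi in THF at −78 °C gives the stannyl ester F4, and LiOH in THF/MeOH/H2O followed by buffering to pH 6 returns to the route at acid 27.

Step 8. Control of the alkene geometry may be incomplete, and the basic ylide may enolise the ketone instead of adding to it. The fallback is a Horner–Wittig sequence in which the geometry is fixed by separation of diastereomers; it sets out from iodide 13 and ketone 8. Iodide 13 is treated with LiPPh2 and then H2O2 to give the phosphine oxide F5. Its lithio derivative (n-BuLi, THF, −78 °C) is added to ketone 8 and the diastereomeric adducts are separated on silica. The β-hydroxy phosphine oxide F6 then undergoes stereospecific syn elimination with NaH in DMF and returns to the route at alkene 16 as one geometric isomer.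

Further compounds  
F1 | step 17 | (4R,7Z,11R)-13-(TBDPS-oxy)-3,3,11-trimethyl-7-[(phenylsulfonyl)methyl]-4-(prop-1-en-2-yl)tridec-7-enoic acid | OC(=O)CC(C)(C)[C@H](CC/C(CS(=O)(=O)c1ccccc1)=C/CC[C@@H](C)CCO[Si](c1ccccc1)(c1ccccc1)C(C)(C)C)C(C)=C  
F2 | step 17 | Se-phenyl (4R,7Z,11R)-13-(TBDPS-oxy)-3,3,11-trimethyl-7-[(phenylsulfonyl)methyl]-4-(prop-1-en-2-yl)tridec-7-eneselenoate | O=C([Se]c1ccccc1)CC(C)(C)[C@H](CC/C(CS(=O)(=O)c1ccccc1)=C/CC[C@@H](C)CCO[Si](c1ccccc1)(c1ccccc1)C(C)(C)C)C(C)=C  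
F3 | step 15 | methyl (4R,7Z,11R)-13-(TBDPS-oxy)-7-(chloromethyl)-3,3,11-trimethyl-4-(prop-1-en-2-yl)tridec-7-enoate | COC(=O)CC(C)(C)[C@H](CC/C(CCl)=C/CC[C@@H](C)CCO[Si](c1ccccc1)(c1ccccc1)C(C)(C)C)C(C)=C  
F4 | step 15 | methyl (4R,7Z,11R)-13-(TBDPS-oxy)-3,3,11-trimethyl-4-(prop-1-en-2-yl)-7-[(tributylstannyl)methyl]tridec-7-enoate | COC(=O)CC(C)(C)[C@H](CC/C(C[Sn](CCCC)(CCCC)CCCC)=C/CC[C@@H](C)CCO[Si](c1ccccc1)(c1ccccc1)C(C)(C)C)C(C)=C  
F5 | step 8 | [(4R)-6-(TBDPS-oxy)-4-methylhexyl]diphenylphosphine oxide | O=P(c1ccccc1)(c1ccccc1)CCC[C@@H](C)CCO[Si](c1ccccc1)(c1ccccc1)C(C)(C)C  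
F6 | step 8 | (3S,6R,7S,10R)-12-(TBDPS-oxy)-6-(TBS-oxymethyl)-7-(diphenylphosphoryl)-1,1-dimethoxy-10-methyl-3-(prop-1-en-2-yl)dodecan-6-ol | COC(OC)C[C@H](CC[C@@](O)(CO[Si](C)(C)C(C)(C)C)[C@@H](P(=O)(c1ccccc1)c1ccccc1)CC[C@@H](C)CCO[Si](c1ccccc1)(c1ccccc1)C(C)(C)C)C(C)=C  
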